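## The problem

Compound 20 is a 20-membered cyclophane in which two benzene rings are joined twice: once through a diaryl ether oxygen and once through an unbranched chain of twelve methylene carbons, numbered here C1 (on ring A) to C12 (on ring B). Ring A is 1,3,5-trisubstituted (hydroxyl, ether oxygen, C1). Ring B carries the ether oxygen between two hydroxyl groups, with C12 para to that oxygen. There is no stereocentre, so the task is purely constitutional: close a large ring and fix the chain at exactly twelve carbons. The chain is saturated and bears no functional group, so whatever handle closes the ring must afterwards disappear completely. The ether oxygen is flanked by two ortho oxygen substituents on ring B; this crowded C–O bond is better made early and intermolecularly than used for ring closure. The three phenols, in particular the 2-aryloxyresorcinol unit of ring B, are electron-rich and would not survive copper/oxygen, peracid or strong base in free form, so they are carried as ethers and released last. The enabling feature is that C1 is benzylic to ring A and joined to C2 by an ordinary CH2–CH2 bond: a sulfonyl group placed between C1 and C2 gives a benzyl alkyl sulfone whose C–S bonds come from sulfide and two primary bromides, and whose C1 hydrogens are the most acidic in the molecule, so that extrusion of SO2 rebuilds C1–C2 as an alkene that hydrogenation then removes.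

## Retrosynthesis

**20 from 19.** The three O–H bonds are traced back to O–CH3 bonds. Methyl ethers are chosen because two are already present in syringaldehyde 1 and the third in boronic acid 8, and because they tolerate every reagent of the route. The forward step must cleave three aryl methyl ethers and spare the diaryl ether.

**19 from 18.** A C1=C2 double bond is introduced retrosynthetically. It is the retron of a sulfone extrusion, and the forward hydrogenation erases its geometry, so styrene 18 may be a mixture of isomers.

**18 from 15 (key disconnection).** The C1=C2 bond is cut and both carbons are reconnected through a sulfonyl group, giving the 21-membered sulfone 15. This cut is preferred to any cut deeper in the chain because C1 is benzylic: its carbanion forms readily for the halogen transfer, and its electrophilic precursor is a reactive benzylic bromide. The mirror-image cut at C11–C12 next to ring B would serve equally in principle. It is not used because the C1 choice lets ring A arrive with nothing more than a formyl group, while the long chain is built on ring B in one olefination. The carbon–carbon bond then forms by closure of a three-membered ring within an existing macrocycle, not by an end-to-end macrocyclisation.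

**15 from 13 from 11.** The sulfone is taken back to sulfide 13, and both C–S bonds are cut to give dibromide 11 and inorganic sulfide. Ring closure thus becomes an S-alkylation by a strong, unhindered, weakly basic nucleophile, the most forgiving way to close a 21-membered ring. The forward reaction needs high dilution and clean SN2 chemistry at two primary carbons.

**11 from 10 from 9.** Both bromides are traced to hydroxyl groups (diol 10), and the benzylic hydroxyl to the formyl group of hydroxy aldehyde 9. Keeping the two chain termini at different oxidation levels until after the ether coupling means that neither needs protection.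

**9 from 7 and 8.** The diaryl ether is cut at the O–C bond on the ring A side. The oxygen then belongs to phenol 7, where syringaldehyde already provides it, and ring A enters as boronic acid 8, which brings the methoxy group and the formyl carbon that becomes C1. Cutting on the ring B side would require an electrophile flanked by two methoxy groups. The forward reaction must arylate a hindered phenol in the presence of a free primary alcohol and an aldehyde; the copper-mediated coupling of boronic acids does this at room temperature.

**7 from 6 from 2 and 4; 2 from 1; 4 from 3.** The C11=C12 bond is cut by a Wittig disconnection into O-benzylsyringaldehyde 2 (C12) and phosphonium salt 4 (C2–C11), which come from syringaldehyde 1 and 10-bromodecan-1-ol 3. One hydrogenation of alkene 6 saturates the chain and removes the benzyl group, so the protecting group costs one step only.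

## Roads not taken

**Alternative 1:** The cut runs through ring A itself. The two ring bonds flanking the CH between the hydroxyl-bearing and the ether-bearing carbon, together with the bond from the ether-bearing carbon to the next CH, are traced back to cyclobutenone A2, a 3-alkylcyclobutenone tethered through the complete C12 chain to ring B, whose phenolic oxygen carries an ethynyl group. On heating, 4π opening to a vinylketene, [2+2] addition to the ynol ether, a second 4π opening and 6π closure would build ring A and the macrocycle at once and give A1, the ring B dimethyl ether of 20, with the ring A phenol already free.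

- Merits: two C–C bonds and both rings form in one operation, the 1,3-relationship of hydroxyl and ether oxygen is fixed by the mechanism, no hindered diaryl ether coupling is needed, and only one demethylation separates A1 from 20 (against four steps after ring closure in the chosen plan).
- Weak points: an aryl ethynyl ether on a doubly ortho-substituted, electron-rich ring is laborious to prepare and sensitive to acid and heat. The macrocyclising event is the capture of a short-lived vinylketene by an alkyne twelve methylenes away; at the dilution a 20-membered ring requires, ketene dimerisation and adventitious trapping have time to compete. A2 also needs its own multistep assembly.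
- Comparison: the alternative is more convergent and shorter after ring closure. The chosen plan sets against this a ring closure by thiolate alkylation and a C–C bond formation that is not entropy-limited.

**Alternative 2:** The chain is cut at C8–C9 and C9–C10, with C9 supplied by tosylmethyl isocyanide A5 and the two arms by dibromide A4 (eight carbons on ring A, three on ring B). Double alkylation under high dilution would give macrocyclic α-tosyl isocyanide A3, racemic at C9. Acid hydrolysis to ketone A6 and deoxygenation would then reach 19.

- Merits: the dialkylation is a proven route to cyclophanes, it closes the ring directly by C–C bonds at a position remote from both arenes, and it needs two steps from ring closure to 19 against three in the chosen plan. On that count it is slightly better.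
- Weak points: A4 requires two different carbon arms, each built by its own C–C bond-forming sequence, so fragment synthesis is longer than the single olefination used here. The ring-closing step is the alkylation of a hindered, monoalkylated sulfonyl carbanion, which is slower and more basic than a thiolate and therefore more exposed to oligomerisation and elimination. The deoxygenation of A6 is harsh.
- Comparison: the chosen plan sets against the shorter end game a simpler precursor (both electrophilic termini from diol 10) and a softer ring-closing nucleophile.

**Alternative 3:** The chain is cut at C2=C3 and C10=C11. Bis-allyl diaryl ether A8 supplies C1–C2 and C11–C12, and cyclooctene A9 supplies C3–C10. A ruthenium alkylidene formed at one allyl group would open A9 and close on the other allyl group to give macrocyclic diene A7, which hydrogenation would convert into 19.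

- Merits: this is clearly the shortest road. A8 could come from allyl phenol A10 and a 3-allyl-5-methoxyphenyl partner in one ether coupling, and only metathesis, hydrogenation and demethylation would follow: roughly five or six steps against twelve.
- Weak points: the result depends on inserting exactly one molecule of A9. Direct closure of A8, insertion of two or more units and ring-opening polymerisation of A9 all compete and give homologues that differ by C8H14. Isomerisation of allylarenes to propenylarenes by ruthenium hydrides, followed by metathesis, would clip single carbons from the chain and give homologues that are nearly inseparable from A7.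
- Comparison: in step economy the alternative is superior. The chosen plan sets against it a chain length fixed by construction (C1 from the formyl carbon of 8, C2–C11 from 3, C12 from the formyl carbon of 1) and a ring closure whose product does not depend on a statistical distribution.

Key step: step 10

Assumption: 20 has no stereocentre; the double bonds of 6 and 18 are written without geometry because each is expected as a mixture of isomers that converges on hydrogenation, and the transient stereocentres of 14, 16 and 17 are racemic.

## Route

Step 1
Reactants: 1 syringaldehyde (4-hydroxy-3,5-dimethoxybenzaldehyde)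
Product: 2 4-(benzyloxy)-3,5-dimethoxybenzaldehyde
Conditions: BnBr, K2CO3, DMF, rt
Reagents that add atoms: benzyl bromide, BrCc1ccccc1
Why: Williamson O-benzylation of the phenoxide; masking the phenol keeps the para-formyl group electrophilic for the olefination, and the benzyl group is removed in step 4 without an extra operation.

Step 2
Reactants: 3 10-bromodecan-1-ol
Product: 4 (10-hydroxydecyl)triphenylphosphonium bromide
Conditions: PPh3, MeCN, reflux
Reagents that add atoms: triphenylphosphine, c1ccc(cc1)P(c1ccccc1)c1ccccc1
Why: SN2 quaternisation of triphenylphosphine by a primary bromide; the free hydroxyl group does not interfere.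

Step 3
Reactants: 4 (10-hydroxydecyl)triphenylphosphonium bromide; 2 4-(benzyloxy)-3,5-dimethoxybenzaldehyde
Product: 6 11-[4-(benzyloxy)-3,5-dimethoxyphenyl]undec-10-en-1-ol (mixture of alkene isomers), via ylide alkoxide 5 (not isolated)
Conditions: NaN(SiMe3)2 (2.1 equiv), THF, 0 °C; then 2, −78 °C → rt; H2O work-up
Reagents that add atoms: none
Why: Wittig olefination with a non-stabilised ylide; two equivalents of base give the alkoxide ylide 5, which adds to the non-enolisable aldehyde and forms C11=C12. The geometry is irrelevant because step 4 saturates the bond.

Step 4
Reactants: 6 11-[4-(benzyloxy)-3,5-dimethoxyphenyl]undec-10-en-1-ol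
Product: 7 4-(11-hydroxyundecyl)-2,6-dimethoxyphenol
Conditions: H2 (1 atm), 10% Pd/C, EtOAc/EtOH, rt
Reagents that add atoms: none
Why: Heterogeneous hydrogenation saturates the styrenyl double bond and hydrogenolyses the benzyl ether in the same operation, releasing the phenol for step 5; methyl ethers and the primary alcohol are inert.

Step 5
Reactants: 7 4-(11-hydroxyundecyl)-2,6-dimethoxyphenol; 8 (3-formyl-5-methoxyphenyl)boronic acid
Product: 9 3-[4-(11-hydroxyundecyl)-2,6-dimethoxyphenoxy]-5-methoxybenzaldehyde
Conditions: Cu(OAc)2 (1 equiv), pyridine, 4 Å molecular sieves, CH2Cl2, O2 (1 atm), rt
Reagents that add atoms: none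
Why: Chan–Lam O-arylation: the aryl group of 8 is transferred to copper, the phenoxide binds, and C–O reductive elimination from trivalent copper forms the diaryl ether at room temperature, with O2 returning copper to the divalent state. The phenol, far more acidic than the aliphatic alcohol, is the oxygen that is arylated; the formyl group is a spectator, and 2,6-disubstituted phenols are established substrates.

Step 6
Reactants: 9 3-[4-(11-hydroxyundecyl)-2,6-dimethoxyphenoxy]-5-methoxybenzaldehyde
Product: 10 11-{4-[3-(hydroxymethyl)-5-methoxyphenoxy]-3,5-dimethoxyphenyl}undecan-1-ol
Conditions: NaBH4, MeOH/THF, 0 °C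
Reagents that add atoms: none
Why: Borohydride reduction of an aromatic aldehyde to the benzylic alcohol; nothing else in 9 is reducible.

Step 7
Reactants: 10 11-{4-[3-(hydroxymethyl)-5-methoxyphenoxy]-3,5-dimethoxyphenyl}undecan-1-ol
Product: 11 5-(11-bromoundecyl)-2-[3-(bromomethyl)-5-methoxyphenoxy]-1,3-dimethoxybenzene
Conditions: CBr4, PPh3, CH2Cl2, 0 °C → rt
Reagents that add atoms: carbon tetrabromide, BrC(Br)(Br)Br
Why: Appel reaction: both primary hydroxyl groups are activated as alkoxyphosphonium ions and displaced by bromide under neutral conditions that leave the electron-rich arenes and ethers untouched.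

Step 8
Reactants: 11 5-(11-bromoundecyl)-2-[3-(bromomethyl)-5-methoxyphenoxy]-1,3-dimethoxybenzene
Product: 13 21-membered cyclic sulfide (tri-O-methyl; ring A–C1H2–S–(CH2)11–ring B closed by the diaryl ether oxygen), via bromo thiolate 12 (not isolated)
Conditions: Na2S·9H2O, EtOH/THF, 60 °C, high dilution (11 and the sulfide added slowly and simultaneously, final concentration about 1 mM)
Reagents that add atoms: sodium sulfide nonahydrate, [Na+].[Na+].[S-2].O.O.O.O.O.O.O.O.O
Why: Double SN2 thioetherification under high dilution, the standard entry to thiacyclophanes: sulfide attacks the more reactive benzylic bromide first and thiolate 12 then closes the 21-membered ring on the primary alkyl bromide. Slow simultaneous addition keeps electrophile and sulfide scarce so that ring closure outruns chain growth.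

Step 9
Reactants: 13 21-membered cyclic sulfide
Product: 15 21-membered cyclic benzyl alkyl sulfone (tri-O-methyl; SO2 between C1 and C2), via sulfoxide 14 (not isolated)
Conditions: mCPBA (2.2 equiv), CH2Cl2, 0 °C → rt
Reagents that add atoms: 3-chloroperbenzoic acid, OOC(=O)c1cccc(Cl)c1
Why: Peracid oxidation of the sulfide to the sulfone through sulfoxide 14; sulfur is oxidised much faster than the alkoxyarenes and no alkene is present.

Step 10
Reactants: 15 21-membered cyclic benzyl alkyl sulfone
Product: 18 20-membered macrocyclic styrene (tri-O-methyl; C1=C2; mixture of alkene isomers), via alpha-bromo sulfone 16 (not isolated), via episulfone 17 (not isolated)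
Conditions: KOH/Al2O3, CBr2F2, t-BuOH/CH2Cl2, 0 °C → rt
Reagents that add atoms: none
Why: Ramberg–Bäcklund reaction with halogenation in the flask, the classical ring contraction of benzylic thiacyclophane dioxides. Hydroxide on alumina removes a proton from C1, the α carbon activated by both the sulfonyl group and ring A, and the carbanion takes bromine from CBr2F2 to give 16. Deprotonation at C2 then displaces bromide in a 1,3-elimination, a 3-exo-tet closure to thiirane dioxide 17 that forms the C1–C2 bond. Episulfone 17 loses SO2 at or below room temperature, so the 21-membered ring contracts to the 20-membered carbocycle without an end-to-end closure; only a three-membered ring has to form inside a macrocycle that already exists. The stereocentres at C1 and C2 of 16 and 17 are transient and uncontrolled, and the alkene mixture they produce converges in step 11. The step needs a single halogenation at a sulfone α carbon and none on the two alkoxy-rich arenes; this is secured because CBr2F2 transfers bromine only to carbanions, the C1 carbanion is by far the most stabilised, and the monobromo sulfone should cyclise faster than it is brominated again. Aryl methyl ethers and the diaryl ether are inert to KOH.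

Step 11
Reactants: 18 20-membered macrocyclic styrene
Product: 19 tri-O-methyl ether of the target (saturated 20-membered macrocycle)
Conditions: H2 (1 atm), 10% Pd/C, EtOAc, rt
Reagents that add atoms: none
Why: Catalytic hydrogenation of a 1,2-disubstituted styrenyl alkene; both geometric isomers give the same saturated chain and the aryl ethers are inert.

Step 12
Reactants: 19 tri-O-methyl ether of the target
Product: 20 target triphenol CNP0314249.0
Conditions: BBr3 (6 equiv), CH2Cl2, −78 °C → rt, argon; then H2O, 0 °C
Reagents that add atoms: none
Why: Lewis-acid demethylation: BBr3 coordinates each methoxy oxygen and bromide removes the methyl group by SN2, while the diaryl ether offers no sp3 carbon for attack and is retained. Hydrolysis of the aryl borates on work-up releases the three phenols, and exclusion of air protects the electron-rich product.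

## Compound list

1 | syringaldehyde (4-hydroxy-3,5-dimethoxybenzaldehyde) | COc1cc(C=O)cc(OC)c1O | starting material
2 | 4-(benzyloxy)-3,5-dimethoxybenzaldehyde | COc1cc(C=O)cc(OC)c1OCc1ccccc1 | intermediate
3 | 10-bromodecan-1-ol | OCCCCCCCCCCBr | starting material
4 | (10-hydroxydecyl)triphenylphosphonium bromide | OCCCCCCCCCC[P+](c1ccccc1)(c1ccccc1)c1ccccc1.[Br-] | intermediate
5 | sodium 10-(triphenylphosphoranylidene)decan-1-olate (ylide alkoxide, formed in the flask) | [Na+].[O-]CCCCCCCCCC=P(c1ccccc1)(c1ccccc1)c1ccccc1 | intermediate
6 | 11-[4-(benzyloxy)-3,5-dimethoxyphenyl]undec-10-en-1-ol (mixture of alkene isomers) | COc1cc(C=CCCCCCCCCCO)cc(OC)c1OCc1ccccc1 | intermediate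
7 | 4-(11-hydroxyundecyl)-2,6-dimethoxyphenol | COc1cc(CCCCCCCCCCCO)cc(OC)c1O | intermediate
8 | (3-formyl-5-methoxyphenyl)boronic acid | COc1cc(C=O)cc(B(O)O)c1 | starting material
9 | 3-[4-(11-hydroxyundecyl)-2,6-dimethoxyphenoxy]-5-methoxybenzaldehyde | COc1cc(C=O)cc(Oc2c(OC)cc(CCCCCCCCCCCO)cc2OC)c1 | intermediate
10 | 11-{4-[3-(hydroxymethyl)-5-methoxyphenoxy]-3,5-dimethoxyphenyl}undecan-1-ol | COc1cc(CO)cc(Oc2c(OC)cc(CCCCCCCCCCCO)cc2OC)c1 | intermediate
11 | 5-(11-bromoundecyl)-2-[3-(bromomethyl)-5-methoxyphenoxy]-1,3-dimethoxybenzene | COc1cc(CBr)cc(Oc2c(OC)cc(CCCCCCCCCCCBr)cc2OC)c1 | intermediate
12 | sodium {3-[4-(11-bromoundecyl)-2,6-dimethoxyphenoxy]-5-methoxyphenyl}methanethiolate (formed in the flask) | COc1cc(C[S-])cc(Oc2c(OC)cc(CCCCCCCCCCCBr)cc2OC)c1.[Na+] | intermediate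
13 | 21-membered cyclic sulfide: ring A (3-methoxy, 5-aryloxy) bound through C1H2–S–(CH2)11 to the position para to the ether oxygen of ring B (2,6-dimethoxy) | COc1cc2cc(c1)Oc1c(OC)cc(cc1OC)CCCCCCCCCCCSC2 | intermediate
14 | the corresponding cyclic sulfoxide (racemic at sulfur, formed in the flask) | COc1cc2cc(c1)Oc1c(OC)cc(cc1OC)CCCCCCCCCCCS(=O)C2 | intermediate
15 | the corresponding 21-membered cyclic benzyl alkyl sulfone | COc1cc2cc(c1)Oc1c(OC)cc(cc1OC)CCCCCCCCCCCS(=O)(=O)C2 | intermediate
16 | sulfone 15 bearing bromine on the benzylic carbon C1 (racemic, formed in the flask) | COc1cc2cc(c1)Oc1c(OC)cc(cc1OC)CCCCCCCCCCCS(=O)(=O)C2Br | intermediate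
17 | episulfone: thiirane 1,1-dioxide spanning C1 and C2 of the 20-membered carbocycle (racemic, cis and trans, formed in the flask) | COc1cc2cc(c1)Oc1c(OC)cc(cc1OC)CCCCCCCCCCC3C2S3(=O)=O | intermediate
18 | 20-membered macrocyclic styrene, tri-O-methyl, C1=C2 (mixture of alkene isomers) | COc1cc2cc(c1)Oc1c(OC)cc(cc1OC)CCCCCCCCCCC=C2 | intermediate
19 | tri-O-methyl ether of the target: (CH2)12 chain from ring A (3-methoxy, 5-aryloxy) to the position para to the ether oxygen of ring B (2,6-dimethoxy) | COc1cc2cc(c1)Oc1c(OC)cc(cc1OC)CCCCCCCCCCCC2 | intermediate
20 | CNP0314249.0: 20-membered diaryl ether cyclophane, ring A 3-hydroxy-5-aryloxy, ring B 2,6-dihydroxy, (CH2)12 bridge | Oc1cc2cc(c1)Oc1c(O)cc(cc1O)CCCCCCCCCCCC2 | target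

## Step count and risks

Total steps: 12. Longest linear sequence: 11 steps (1 → 2 → 6 → 7 → 9 → 10 → 11 → 13 → 15 → 18 → 19 → 20); step 2 is the only step off this line.

**Step 10 (key step).** The likely failures are halogenation running past the monobromo stage at C1, capture of the difluorocarbene released from CBr2F2 by the newly formed styrene double bond, and sluggish closure to the episulfone in unfavourable ring conformations, which would leave 16 open to hydrolysis. The fallback separates halogenation from elimination and moves it to the sulfide oxidation level. It sets out from sulfide 13: N-chlorosuccinimide in CH2Cl2 should chlorinate the benzylic carbon through a chlorosulfonium and thionium ion to give the alpha-chloro sulfide F1. Immediate oxidation with mCPBA would give the alpha-chloro sulfone F2. KOt-Bu in THF at low temperature would then effect the 1,3-elimination through 17 and return to the route at 18. No carbene source and no excess halogenating agent are present in the elimination step.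

**Step 8.** The likely failures are intermolecular S-alkylation overtaking closure of the 21-membered ring, and substitution by sulfide at both termini before closure, which leads to dithiol and disulfide material. The fallback makes the two C–S bonds one at a time. It sets out from dibromide 11: one equivalent of KSAc in acetone at 0 °C should displace the benzylic bromide selectively and give S-{3-[4-(11-bromoundecyl)-2,6-dimethoxyphenoxy]-5-methoxybenzyl} thioacetate F3. Slow addition of F3 to NaOMe in MeOH/THF at high dilution would release thiolate 12 when no benzylic electrophile remains, and closure on the alkyl bromide returns to the route at 13.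

**Step 5.** The likely failures are oxidation of the electron-rich para-alkyl-2,6-dimethoxyphenol by divalent copper and oxygen, and slow C–O bond formation at the doubly ortho-substituted oxygen while protodeboronation and homocoupling consume 8. The fallback replaces the oxidative coupling by an Ullmann-type coupling without oxygen and changes the oxidation level of the ring A partner. It sets out from phenol 7: coupling with purchased methyl 3-bromo-5-methoxybenzoate (COC(=O)c1cc(Br)cc(OC)c1) with CuI, picolinic acid and K3PO4 in DMSO at 90 °C under argon should give methyl 3-[4-(11-hydroxyundecyl)-2,6-dimethoxyphenoxy]-5-methoxybenzoate F4. LiAlH4 in THF would reduce F4 to the diol and return to the route at 10; any ester exchange with the free alcohol during the coupling is undone by the same reduction. Compound 9 is bypassed and the step count is unchanged.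

## Further compounds

F1 | step 10 | cyclic sulfide 13 bearing chlorine on the benzylic carbon C1 (racemic) | COc1cc2cc(c1)Oc1c(OC)cc(cc1OC)CCCCCCCCCCCSC2Cl
F2 | step 10 | cyclic sulfone 15 bearing chlorine on the benzylic carbon C1 (racemic) | COc1cc2cc(c1)Oc1c(OC)cc(cc1OC)CCCCCCCCCCCS(=O)(=O)C2Cl
F3 | step 8 | S-{3-[4-(11-bromoundecyl)-2,6-dimethoxyphenoxy]-5-methoxybenzyl} thioacetate | CC(=O)SCc1cc(OC)cc(Oc2c(OC)cc(CCCCCCCCCCCBr)cc2OC)c1
F4 | step 5 | methyl 3-[4-(11-hydroxyundecyl)-2,6-dimethoxyphenoxy]-5-methoxybenzoate | COC(=O)c1cc(OC)cc(Oc2c(OC)cc(CCCCCCCCCCCO)cc2OC)c1
A1 | alternative 1 | ring B di-O-methyl ether of the target (ring A phenol free) | Oc1cc2cc(c1)Oc1c(OC)cc(cc1OC)CCCCCCCCCCCC2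
A2 | alternative 1 | 3-[12-(4-ethynyloxy-3,5-dimethoxyphenyl)dodecyl]cyclobut-2-en-1-one | O=C1C=C(CCCCCCCCCCCCc2cc(OC)c(OC#C)c(OC)c2)C1
A3 | alternative 2 | macrocyclic alpha-tosyl isocyanide, quaternary at C9 (racemic) | COc1cc2cc(c1)Oc1c(OC)cc(cc1OC)CCCC(S(=O)(=O)c3ccc(C)cc3)([N+]#[C-])CCCCCCCC2
A4 | alternative 2 | 5-(3-bromopropyl)-2-[3-(8-bromooctyl)-5-methoxyphenoxy]-1,3-dimethoxybenzene | COc1cc(CCCCCCCCBr)cc(Oc2c(OC)cc(CCCBr)cc2OC)c1
A5 | alternative 2 | tosylmethyl isocyanide | Cc1ccc(cc1)S(=O)(=O)C[N+]#[C-]
A6 | alternative 2 | macrocyclic ketone, carbonyl at C9, tri-O-methyl | COc1cc2cc(c1)Oc1c(OC)cc(cc1OC)CCCC(=O)CCCCCCCC2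
A7 | alternative 3 | macrocyclic diene, C2=C3 and C10=C11, tri-O-methyl (mixture of alkene isomers) | COc1cc2cc(c1)Oc1c(OC)cc(cc1OC)CC=CCCCCCCC=CC2
A8 | alternative 3 | 5-allyl-2-(3-allyl-5-methoxyphenoxy)-1,3-dimethoxybenzene | COc1cc(CC=C)cc(Oc2c(OC)cc(CC=C)cc2OC)c1
A9 | alternative 3 | (Z)-cyclooctene | C1CC/C=C\CCC1
A10 | alternative 3 | 4-allyl-2,6-dimethoxyphenol | COc1cc(CC=C)cc(OC)c1O
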